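**Retrosynthetic overview** (labdane numbering: ring A = C1–C2–C3–C4–C5–C10, ring B = C5–C6–C7–C8–C9–C10; C11–C12 linker, C13–C16 butenolide, C17 on C8, C18/C19 on C4, C20 on C10)
1. C12–C13 is cut last: the C9 vinyl group is hydroborated and coupled (sp3–sp2 Suzuki–Miyaura) with 3-bromofuran-2(5H)-one, so the lactone arrives as an intact ring and is never closed in the route.
2. C4(CH2OH)2 comes from a C4 ketone: Wittig homologation gives the C18 aldehyde, and aldol/crossed Cannizzaro reaction with formaldehyde adds C19.
3. Ring A is cut by a Diels–Alder disconnection at C1–C10 and C2–C3: the ring-B diene C3=C4(OEt)–C5=C10(CH3) plus phenyl vinyl sulfone as an ethylene equivalent (C1–C2).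
4. Enabling feature: ring A is unsubstituted at C1, C2 and C3, and C4 is achiral (two identical CH2OH groups) next to the ring-fusion carbon C5. Ring A therefore equals "cyclohexanone at C4 + ethylene"; the quaternary C10 is the diene terminus inside ring B, and the C4 carbonyl lets C5 equilibrate to the trans fusion.
5. Ring order: ring B first (step 2; C8 from an enantioselective Michael addition, C9 by trans cuprate addition), then ring A (step 5), the last ring closed.

Key step: step 5

Remark: 9 is drawn as the expected ortho/para, endo cycloadduct; the position and configuration of the sulfonyl group are immaterial because step 6 replaces it by hydrogen, and C4 in 12–14 needs no control because it ends with two identical CH2OH groups.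

Step 1
Reactants: 1 3-(benzyloxy)propanal; 2 pent-1-en-3-one
Product: 3 (R)-2-[(benzyloxy)methyl]-5-oxoheptanal
Conditions: (R)-2-[diphenyl(trimethylsilyloxy)methyl]pyrrolidine (10 mol %), ethyl 3,4-dihydroxybenzoate (20 mol %), CH2Cl2, 4 °C
Reagents that add atoms: none
Why: Enamine-mediated organocatalytic Michael addition of an aldehyde to a vinyl ketone, in which the (R)-diarylprolinol silyl ether shields one face of the E-enamine so that the new C7–C8 bond is formed with R configuration at C8.

Step 2
Reactants: 3 (R)-2-[(benzyloxy)methyl]-5-oxoheptanal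
Product: 4 (S)-4-[(benzyloxy)methyl]-2-methylcyclohex-2-en-1-one
Conditions: TsOH·H2O (10 mol %), toluene, 4 Å molecular sieves, 60 °C
Reagents that add atoms: none
Why: Acid-catalysed intramolecular aldol condensation (Robinson-type closure of a 1,5-keto aldehyde) in which only the ethyl CH2 (C10) can reach the aldehyde through a six-membered transition state, giving ring B as the 2-methyl enone with C8 untouched (the descriptor changes from R to S by priority only).

Step 3
Reactants: 4 (S)-4-[(benzyloxy)methyl]-2-methylcyclohex-2-en-1-one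
Product: 6 (3R,4S)-4-[(benzyloxy)methyl]-2-methyl-3-vinylcyclohex-1-en-1-yl trifluoromethanesulfonate, via bromomagnesium enolate 5 (not isolated)
Conditions: CH2=CHMgBr, CuBr·SMe2 (10 mol %), THF, −78 to −40 °C; then 2-[N,N-bis(trifluoromethylsulfonyl)amino]-5-chloropyridine, −78 to 23 °C
Reagents that add atoms: vinylmagnesium bromide (C=C[Mg]Br); 2-[N,N-bis(trifluoromethylsulfonyl)amino]-5-chloropyridine (O=S(=O)(N(c1ccc(Cl)cn1)S(=O)(=O)C(F)(F)F)C(F)(F)F)
Why: Copper-catalysed conjugate addition of the vinyl Grignard reagent occurs anti to the C8 substituent (trans-3,4 product, setting C9), and the regiodefined enolate is O-sulfonylated by the triflimide to the tetrasubstituted enol triflate.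

Step 4
Reactants: 6 (3R,4S)-4-[(benzyloxy)methyl]-2-methyl-3-vinylcyclohex-1-en-1-yl trifluoromethanesulfonate
Product: 7 ({[(1S,2R)-4-(1-ethoxyvinyl)-3-methyl-2-vinylcyclohex-3-en-1-yl]methoxy}methyl)benzene
Conditions: Bu3Sn[C(OEt)=CH2], Pd(PPh3)4 (5 mol %), CuI (10 mol %), LiCl, THF, 65 °C; chromatography on Et3N-deactivated silica
Reagents that add atoms: tributyl(1-ethoxyvinyl)stannane (CCCC[Sn](CCCC)(CCCC)C(=C)OCC)
Why: Stille cross-coupling of the enol triflate with the α-ethoxyvinyl stannane (LiCl for transmetalation, CuI for the hindered partner) gives the 2-ethoxy-1,3-diene C3=C4(OEt)–C5=C10 without touching the stereocentres.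

Step 5
Reactants: 7 ({[(1S,2R)-4-(1-ethoxyvinyl)-3-methyl-2-vinylcyclohex-3-en-1-yl]methoxy}methyl)benzene; 8 phenyl vinyl sulfone
Product: 9 (1R,2S,8R,8aS)-2-[(benzyloxy)methyl]-5-ethoxy-8a-methyl-8-(phenylsulfonyl)-1-vinyl-1,2,3,4,6,7,8,8a-octahydronaphthalene
Conditions: 8 (4 equiv), 2,6-di-tert-butyl-4-methylphenol (cat.), toluene, 120 °C, sealed tube; chromatography on Et3N-deactivated silica
Reagents that add atoms: none
Why: Thermal normal-electron-demand Diels–Alder reaction between the electron-rich 2-ethoxy diene C3=C4(OEt)–C5=C10 and phenyl vinyl sulfone, an established ethylene equivalent; the closest known reaction type is the cycloaddition of 2-silyloxy- or 2-alkoxy-1-vinylcyclohexenes with vinyl sulfones and acrylates. Ring A is closed by an intermolecular [4+2] cycloaddition, suprafacial on both partners, that forms C2–C3 (leading bond, at the unhindered nucleophilic terminus) and C1–C10 (lagging bond, creating the quaternary centre) and leaves the C4=C5 enol ether. The C10 configuration is controlled by the adjacent C9 stereocentre: allylic 1,2-strain with the C10 methyl group places the C9 vinyl group pseudoaxial and the dienophile adds to the opposite diene face, so that C1 ends trans to C11 and the methyl group cis to it. The sulfonyl-bearing carbon (expected at C1 by the ortho/para rule, endo) is a temporary stereocentre whose regio- and stereochemistry does not matter because step 6 removes the sulfonyl group. The step needs facial selectivity at C10 (secured by the pseudoaxial C9 substituent) and site selectivity for the conjugated, donor-substituted diene over the isolated vinyl group (secured electronically); C5 is deliberately left sp2 so that the ring fusion can be set afterwards under thermodynamic control.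

Step 6
Reactants: 9 (1R,2S,8R,8aS)-2-[(benzyloxy)methyl]-5-ethoxy-8a-methyl-8-(phenylsulfonyl)-1-vinyl-1,2,3,4,6,7,8,8a-octahydronaphthalene
Product: 11 (4aS,5R,6S,8aS)-6-(hydroxymethyl)-4a-methyl-5-vinyloctahydronaphthalen-1(2H)-one, via desulfonylated enol ether alcohol 10 (not isolated)
Conditions: Li, NH3(l)/THF, −78 °C; NH4Cl; then 1 M HCl, THF, 23 °C (any cis-fused epimer is returned to the acid equilibration)
Reagents that add atoms: water (O)
Why: Dissolving-metal reduction cleaves the alkyl aryl sulfone C–S bond and the benzyl ether in one operation while the enol ether masks the ketone and the isolated vinyl group is inert, after which acid hydrolyses the enol ether and equilibrates C5 (α to the C4 ketone) to the more stable trans ring fusion, as in 4-oxo-5α-steroids.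

Step 7
Reactants: 11 (4aS,5R,6S,8aS)-6-(hydroxymethyl)-4a-methyl-5-vinyloctahydronaphthalen-1(2H)-one
Product: 13 (4aR,5R,6S,8aR)-6-(hydroxymethyl)-4a-methyl-5-vinyldecahydronaphthalene-1-carbaldehyde (epimers at the formyl-bearing carbon), via methyl enol ether 12 (not isolated)
Conditions: [Ph3PCH2OMe]Cl, KN(SiMe3)2 (excess), THF, 0 to 40 °C; then 2 M HCl, THF, 23 °C
Reagents that add atoms: (methoxymethyl)triphenylphosphonium chloride (COC[P+](c1ccccc1)(c1ccccc1)c1ccccc1.[Cl-]); water (O)
Why: Wittig methoxymethylenation of the C4 ketone followed by enol ether hydrolysis is the standard one-carbon homologation to the aldehyde (C18), the new C4 centre being epimerisable and irrelevant while C5, no longer enolisable, keeps the trans fusion.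

Step 8
Reactants: 13 (4aR,5R,6S,8aR)-6-(hydroxymethyl)-4a-methyl-5-vinyldecahydronaphthalene-1-carbaldehyde
Product: 15 [(4aS,5R,6S,8aS)-4a-methyl-5-vinyloctahydronaphthalene-1,1,6(2H)-triyl]trimethanol, via hydroxymethyl aldehyde 14 (not isolated)
Conditions: CH2O (37 % aq., excess), KOH, MeOH/H2O, 60 °C
Reagents that add atoms: formaldehyde (C=O)
Why: Tollens condensation, in which aldol addition of the α-branched aldehyde enolate to formaldehyde builds the quaternary C4 and crossed Cannizzaro hydride transfer from a second formaldehyde reduces the now non-enolisable aldehyde, gives two identical CH2OH groups so that no stereocentre is created.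

Step 9
Reactants: 16 furan-2(5H)-one
Product: 18 3-bromofuran-2(5H)-one, via trans-dibromolactone 17 (not isolated)
Conditions: Br2, CH2Cl2, 0 to 23 °C; then Et3N, 0 °C
Reagents that add atoms: bromine (BrBr)
Why: Bromine addition to the conjugated alkene followed by amine-induced dehydrobromination (loss of the acidic α-hydrogen and the β-bromide) is the standard route to the α-bromobutenolide.

Step 10
Reactants: 15 [(4aS,5R,6S,8aS)-4a-methyl-5-vinyloctahydronaphthalene-1,1,6(2H)-triyl]trimethanol; 18 3-bromofuran-2(5H)-one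
Product: 20 3-{2-[(1R,2S,4aS,8aS)-2,5,5-tris(hydroxymethyl)-8a-methyldecahydronaphthalen-1-yl]ethyl}furan-2(5H)-one, via alkylborane 19 (not isolated)
Conditions: 9-BBN (5 equiv), THF, 0 to 23 °C; then 18, PdCl2(dppf) (10 mol %), AsPh3 (10 mol %), Cs2CO3, DMF/H2O, 23 °C
Reagents that add atoms: none
Why: Anti-Markovnikov hydroboration of the terminal vinyl group with 9-BBN (the hydroxyl groups being masked in situ as borinates by excess reagent) and B-alkyl Suzuki–Miyaura coupling with the α-bromo-α,β-unsaturated lactone form the C12–C13 bond and bring in the intact butenolide, aqueous base then releasing the three hydroxyl groups with no stereocentre touched.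

**Compound list**
1 | 3-(benzyloxy)propanal | O=CCCOCc1ccccc1 | starting material
2 | pent-1-en-3-one | C=CC(=O)CC | starting material
3 | (R)-2-[(benzyloxy)methyl]-5-oxoheptanal | O=C[C@@H](COCc1ccccc1)CCC(=O)CC | intermediate
4 | (S)-4-[(benzyloxy)methyl]-2-methylcyclohex-2-en-1-one | O=C1CC[C@H](COCc2ccccc2)C=C1C | intermediate
5 | bromomagnesium (3R,4S)-4-[(benzyloxy)methyl]-2-methyl-3-vinylcyclohex-1-en-1-olate | CC1=C(O[Mg]Br)CC[C@H](COCc2ccccc2)[C@H]1C=C | intermediate (not isolated)
6 | (3R,4S)-4-[(benzyloxy)methyl]-2-methyl-3-vinylcyclohex-1-en-1-yl trifluoromethanesulfonate | CC1=C(OS(=O)(=O)C(F)(F)F)CC[C@H](COCc2ccccc2)[C@H]1C=C | intermediate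
7 | ({[(1S,2R)-4-(1-ethoxyvinyl)-3-methyl-2-vinylcyclohex-3-en-1-yl]methoxy}methyl)benzene | CC1=C(C(=C)OCC)CC[C@H](COCc2ccccc2)[C@H]1C=C | intermediate
8 | phenyl vinyl sulfone | C=CS(=O)(=O)c1ccccc1 | starting material
9 | (1R,2S,8R,8aS)-2-[(benzyloxy)methyl]-5-ethoxy-8a-methyl-8-(phenylsulfonyl)-1-vinyl-1,2,3,4,6,7,8,8a-octahydronaphthalene | C[C@@]12[C@H](S(=O)(=O)c3ccccc3)CCC(OCC)=C1CC[C@H](COCc3ccccc3)[C@H]2C=C | intermediate
10 | [(1R,2S,8aS)-5-ethoxy-8a-methyl-1-vinyl-1,2,3,4,6,7,8,8a-octahydronaphthalen-2-yl]methanol | C[C@@]12CCCC(OCC)=C1CC[C@H](CO)[C@H]2C=C | intermediate (not isolated)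
11 | (4aS,5R,6S,8aS)-6-(hydroxymethyl)-4a-methyl-5-vinyloctahydronaphthalen-1(2H)-one (trans-fused) | C[C@@]12CCCC(=O)[C@H]1CC[C@H](CO)[C@H]2C=C | intermediate
12 | [(1R,2S,4aS,8aS)-5-(methoxymethylidene)-8a-methyl-1-vinyldecahydronaphthalen-2-yl]methanol (E/Z mixture) | C[C@@]12CCCC(=COC)[C@H]1CC[C@H](CO)[C@H]2C=C | intermediate (not isolated)
13 | (4aR,5R,6S,8aR)-6-(hydroxymethyl)-4a-methyl-5-vinyldecahydronaphthalene-1-carbaldehyde (both epimers at C1) | C[C@@]12CCCC(C=O)[C@H]1CC[C@H](CO)[C@H]2C=C | intermediate
14 | (4aS,5R,6S,8aS)-1,6-bis(hydroxymethyl)-4a-methyl-5-vinyldecahydronaphthalene-1-carbaldehyde (both epimers at C1) | C[C@@]12CCCC(CO)(C=O)[C@H]1CC[C@H](CO)[C@H]2C=C | intermediate (not isolated)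
15 | [(4aS,5R,6S,8aS)-4a-methyl-5-vinyloctahydronaphthalene-1,1,6(2H)-triyl]trimethanol | C[C@@]12CCCC(CO)(CO)[C@H]1CC[C@H](CO)[C@H]2C=C | intermediate
16 | furan-2(5H)-one | O=C1OCC=C1 | starting material
17 | trans-3,4-dibromodihydrofuran-2(3H)-one (racemic) | O=C1OCC(Br)C1Br | intermediate (not isolated)
18 | 3-bromofuran-2(5H)-one | O=C1OCC=C1Br | intermediate
19 | B-alkyl-9-BBN adduct of 15 at C12, the three hydroxyl groups bound as 9-BBN borinates | C[C@@]12CCCC(COB3C4CCCC3CCC4)(COB3C4CCCC3CCC4)[C@H]1CC[C@H](COB3C4CCCC3CCC4)[C@H]2CCB3C4CCCC3CCC4 | intermediate (not isolated)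
20 | 3-{2-[(1R,2S,4aS,8aS)-2,5,5-tris(hydroxymethyl)-8a-methyldecahydronaphthalen-1-yl]ethyl}furan-2(5H)-one (CNP0271381.1) | C[C@@]12CCCC(CO)(CO)[C@H]1CC[C@H](CO)[C@H]2CCC1=CCOC1=O | target

**Step count:** 10 steps in total; longest linear sequence 9 steps (steps 1–8 and 10; step 9 is a one-step branch).

**Steps most likely to fail**

Step 5. The cycloaddition may be too slow at the fully substituted diene terminus, so that a 1,5-hydrogen shift from the C10 methyl group into the diene competes at the temperature needed. Facial selectivity at C10 may also erode, because the C8 substituent, axial in the reactive half-chair, lies on the attacked face. The fallback sets out from diene 7 and comes back at ketone 11; it replaces the pericyclic step by an anionic ring closure at low temperature. Mild hydrolysis of 7 (0.5 M HCl, THF, 0 °C) gives the acetylcyclohexene F1. LiN(iPr)2 (THF, −78 °C) forms its cross-conjugated lithium dienolate, which adds to 8 through C3, and the resulting α-sulfonyl carbanion closes ring A by intramolecular Michael addition at C10 (sequential Michael–Michael ring closure). Trapping the final enolate with tBuMe2SiCl/HMPA gives the silyl enol ether F2, which under the conditions of step 6 (Li, NH3; then HCl) gives 11.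

Step 10. Base-induced decomposition of the α-bromobutenolide (ring opening, conjugate addition of hydroxide) may outrun transmetalation of the hindered, borinate-laden alkylborane, or hydroboration may stall because the hydroxyl groups consume the borane. The fallback sets out from triol 15 and comes back at target 20. Et3SiCl/imidazole gives the tris(triethylsilyl) ether F3. 9-BBN followed by NaOH/H2O2 gives the primary alcohol F4, and oxidation with 1,1,1-triacetoxy-1,1-dihydro-1,2-benziodoxol-3(1H)-one gives the aldehyde F5. Wittig reaction with commercial 3-(triphenylphosphoranylidene)dihydrofuran-2(3H)-one (lactone ring again pre-formed) gives the (E)-alkylidene lactone F6. RhCl3·3H2O in ethanol at 80 °C moves the exocyclic double bond into the ring to give the butenolide tris-silyl ether F7, and 1 M HCl in THF removes the silyl groups to give 20.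

Step 1. The enamine of the β-benzyloxy aldehyde may lose benzyl alcohol (retro-oxa-Michael), or the α-stereocentre may partly racemise before the ring is closed in step 2. The fallback sets out from 1 and 2 and comes back at 3; it uses auxiliary-controlled azaenolate alkylation instead of enamine catalysis. Addition of HBr to 2 in the presence of ethane-1,2-diol gives the bromo ketal F8. Condensation of 1 with (S)-1-amino-2-(methoxymethyl)pyrrolidine (SAMP) gives the hydrazone F9. Deprotonation with LiN(iPr)2 (THF, 0 °C) and alkylation with F8 at −100 to −78 °C gives the alkylated hydrazone F10 with the required configuration at C8. Two-phase aqueous oxalic acid, then 1 M HCl in THF, cleaves the hydrazone and the ketal to give 3.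

**Further compounds**
F1 | step 5 | 1-[(3R,4S)-4-[(benzyloxy)methyl]-2-methyl-3-vinylcyclohex-1-en-1-yl]ethan-1-one | CC1=C(C(C)=O)CC[C@H](COCc2ccccc2)[C@H]1C=C
F2 | step 5 | (1R,2S,8R,8aS)-2-[(benzyloxy)methyl]-5-[(tert-butyldimethylsilyl)oxy]-8a-methyl-8-(phenylsulfonyl)-1-vinyl-1,2,3,4,6,7,8,8a-octahydronaphthalene | C[C@@]12[C@H](S(=O)(=O)c3ccccc3)CCC(O[Si](C)(C)C(C)(C)C)=C1CC[C@H](COCc3ccccc3)[C@H]2C=C
F3 | step 10 | tris(triethylsilyl) ether of 15 | C[C@@]12CCCC(CO[Si](CC)(CC)CC)(CO[Si](CC)(CC)CC)[C@H]1CC[C@H](CO[Si](CC)(CC)CC)[C@H]2C=C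
F4 | step 10 | 2-{(1R,2S,4aS,8aS)-8a-methyl-2,5,5-tris[(triethylsilyloxy)methyl]decahydronaphthalen-1-yl}ethan-1-ol | C[C@@]12CCCC(CO[Si](CC)(CC)CC)(CO[Si](CC)(CC)CC)[C@H]1CC[C@H](CO[Si](CC)(CC)CC)[C@H]2CCO
F5 | step 10 | 2-{(1R,2S,4aS,8aS)-8a-methyl-2,5,5-tris[(triethylsilyloxy)methyl]decahydronaphthalen-1-yl}acetaldehyde | C[C@@]12CCCC(CO[Si](CC)(CC)CC)(CO[Si](CC)(CC)CC)[C@H]1CC[C@H](CO[Si](CC)(CC)CC)[C@H]2CC=O
F6 | step 10 | (E)-3-(2-{(1R,2S,4aS,8aS)-8a-methyl-2,5,5-tris[(triethylsilyloxy)methyl]decahydronaphthalen-1-yl}ethylidene)dihydrofuran-2(3H)-one | C[C@@]12CCCC(CO[Si](CC)(CC)CC)(CO[Si](CC)(CC)CC)[C@H]1CC[C@H](CO[Si](CC)(CC)CC)[C@H]2C/C=C3\CCOC3=O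
F7 | step 10 | 3-(2-{(1R,2S,4aS,8aS)-8a-methyl-2,5,5-tris[(triethylsilyloxy)methyl]decahydronaphthalen-1-yl}ethyl)furan-2(5H)-one | C[C@@]12CCCC(CO[Si](CC)(CC)CC)(CO[Si](CC)(CC)CC)[C@H]1CC[C@H](CO[Si](CC)(CC)CC)[C@H]2CCC3=CCOC3=O
F8 | step 1 | 2-(2-bromoethyl)-2-ethyl-1,3-dioxolane | CCC1(CCBr)OCCO1
F9 | step 1 | (S,E)-N-[3-(benzyloxy)propylidene]-2-(methoxymethyl)pyrrolidin-1-amine | COC[C@@H]1CCCN1/N=C/CCOCc1ccccc1
F10 | step 1 | (S,E)-N-{(S)-2-[(benzyloxy)methyl]-4-(2-ethyl-1,3-dioxolan-2-yl)butylidene}-2-(methoxymethyl)pyrrolidin-1-amine | COC[C@@H]1CCCN1/N=C/[C@@H](COCc1ccccc1)CCC1(CC)OCCO1
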